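The route rests on cutting ring A of the eudesmane half at C1'–C10'. Ring B is a p-menthane whose methyl-bearing C10' lies para to C7', so (S)-carvone supplies it with C7' in place. In the key step an iron hydride passes H to C9' of the ring alkene and the tertiary C10' radical closes 6-endo onto the terminal carbon of a vinyl ketone; this one operation makes the C1'–C10' bond, ring A, the trans fusion and the quaternary stereocentre. The precursor is a 2-methylcyclohex-2-ene bearing, cis-1,3, a silyl-protected hydroxyisopropyl group at C7' and a 4-methylpent-1-en-3-one chain at C5'. The labdane acid is joined last by acylation.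

Key step: step 7

Assumption: isocupressic acid 22 (the acid half of the target without its acetyl group) is bought as an isolated natural product; the target is read as the 4'α-O-acyl derivative (equatorial oxygen, 4'β-CH3) of the 5'α-H, 7'β, 10'β-CH3 eudesmane-4',11'-diol, and the acyl group as the axial C19 carboxyl of a normal labdane.

Primed locants are eudesmane numbers (C11' = side-chain carbinol carbon); unprimed locants are labdane numbers.

Step 1
Reactants: 1 (S)-(+)-carvone
Product: 2 (1S,5S)-cis-carveol (OH cis to the isopropenyl group)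
Conditions: NaBH4, CeCl3·7H2O, MeOH, 0 °C
Reagents that add atoms: none
Why: Luche reduction gives clean 1,2-reduction of the enone, and hydride enters axially on the half-chair that keeps the isopropenyl group equatorial, so the carbinol carbon (future C9') carries OH cis to the C7' substituent, the relationship that step 2 relays to C5'.

Step 2
Reactants: 2 (1S,5S)-cis-carveol; 3 triethyl orthopropionate
Product: 6 ethyl 2-[(1S,5R)-2-methyl-5-(prop-1-en-2-yl)cyclohex-2-en-1-yl]propanoate (both C4' epimers), via mixed orthoester 4 (not isolated), via ketene acetal 5 (not isolated)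
Conditions: 3 (excess), EtCO2H (cat.), 140 °C, EtOH distilled off
Reagents that add atoms: none
Why: Johnson–Claisen rearrangement, in which the ketene acetal undergoes a suprafacial [3,3] shift through the conformer with the C–O bond pseudoaxial, so the new C5'–C4' bond forms on the face the oxygen leaves and C5' is set cis to the C7' group, while the alkene moves to C9'=C10' and C4' forms as both epimers, which is harmless because C4' is equilibrated in step 7 and made planar in step 8.

Step 3
Reactants: 6 ethyl 2-[(1S,5R)-2-methyl-5-(prop-1-en-2-yl)cyclohex-2-en-1-yl]propanoate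
Product: 8 ethyl 2-[(1S,5R)-5-(2-hydroxypropan-2-yl)-2-methylcyclohex-2-en-1-yl]propanoate, via alkylmercury acetate 7 (not isolated)
Conditions: Hg(OAc)2, THF/H2O, 0 °C → rt; then NaBH4, aq. NaOH, 0 °C
Reagents that add atoms: water, SMILES O
Why: Oxymercuration–demercuration (Markovnikov hydration) is much faster at the unhindered 1,1-disubstituted isopropenyl alkene than at the trisubstituted ring alkene flanked by C5', so only the C11' tertiary alcohol forms, no stereocentre is made, and the ring alkene is left as the single hydrogen-atom acceptor for step 7.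

Step 4
Reactants: 8 ethyl 2-[(1S,5R)-5-(2-hydroxypropan-2-yl)-2-methylcyclohex-2-en-1-yl]propanoate
Product: 9 ethyl 2-[(1S,5R)-2-methyl-5-[2-(triethylsilyloxy)propan-2-yl]cyclohex-2-en-1-yl]propanoate
Conditions: Et3SiOTf, 2,6-lutidine, CH2Cl2, −78 → 0 °C
Reagents that add atoms: triethylsilyl trifluoromethanesulfonate, SMILES CC[Si](CC)(CC)OS(=O)(=O)C(F)(F)F
Why: Silylation of a tertiary alcohol with a silyl triflate and a hindered pyridine base is standard, and the triethylsilyl ether keeps the C11' oxygen inert to the Grignard, enolate and alkoxide steps and later distinguishes it from the C4' hydroxyl.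

Step 5
Reactants: 9 ethyl 2-[(1S,5R)-2-methyl-5-[2-(triethylsilyloxy)propan-2-yl]cyclohex-2-en-1-yl]propanoate
Product: 10 N-methoxy-N-methyl-2-[(1S,5R)-2-methyl-5-[2-(triethylsilyloxy)propan-2-yl]cyclohex-2-en-1-yl]propanamide
Conditions: MeNH(OMe)·HCl, iPrMgCl, THF, −20 → 0 °C
Reagents that add atoms: N,O-dimethylhydroxylamine hydrochloride, SMILES CNOC.Cl
Why: Aminolysis of the ester by the chloromagnesium amide of N,O-dimethylhydroxylamine (Weinreb amide formation) tolerates the α-branch and the silyl ether and leaves all stereocentres untouched.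

Step 6
Reactants: 10 N-methoxy-N-methylamide; 11 vinylmagnesium bromide
Product: 13 4-[(1S,5R)-2-methyl-5-[2-(triethylsilyloxy)propan-2-yl]cyclohex-2-en-1-yl]pent-1-en-3-one (both C4' epimers), via magnesium chelate 12 (not isolated)
Conditions: THF, −20 → 0 °C; inverse quench into cold 1 M HCl
Reagents that add atoms: none
Why: Grignard addition to a Weinreb amide stops at the chelated tetrahedral intermediate, so a single vinyl group is transferred, and the inverse acidic quench keeps the liberated hydroxylamine from adding to the new enone.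

Step 7
Reactants: 13 vinyl ketone
Product: 15 11'-(triethylsilyloxy)eudesman-3'-one (trans-fused; 4'α-CH3; 5'α-H; 7'β side chain; 10'β-CH3), via C4' epimer mixture 14 (not isolated)
Conditions: Fe(acac)3 (0.3 equiv), PhSiH3, EtOH/HOCH2CH2OH (5:1), 0.02 M, 60 °C; then K2CO3, MeOH, rt
Reagents that add atoms: none
Why: The iron hydride formed from Fe(acac)3 and PhSiH3 in ethanol transfers a hydrogen atom to the less substituted C9' of the ring alkene, the tertiary C10' radical adds to the terminal carbon C1' of the vinyl ketone, and the resulting C2' α-keto radical is reduced by divalent iron to an enolate that ethanol protonates, which returns trivalent iron. The closest known reaction type is the Fe(acac)3/PhSiH3 reductive coupling of unactivated alkenes with enones (metal-hydride hydrogen-atom-transfer Giese addition), including intramolecular cases that set quaternary carbons in decalins. Ring A closes in the 6-endo-trig mode, which is polarity-matched because the nucleophilic radical meets the β-carbon of the enone, whereas the 5-exo alternative would need attack at the α-carbon C2'. The new stereocentre C10' is controlled by C5': with the C5' chain and the C7' group both equatorial on ring B, a chair-like transition state forms the C1'–C10' bond equatorial and trans to C5'–C4' (α face), leaving the C10' methyl axial, β and cis to the C7' arm, and C4' is then brought to the equatorial 4'α-methyl epimer by the carbonate equilibration through the enolate. The step needs hydrogen-atom transfer only at the C9'=C10' alkene and ring closure that outruns reduction of the radical or its addition to a second molecule; the first is secured because the isopropenyl group was hydrated in step 3 and the vinyl ketone is an electron-poor acceptor, the second by the six-membered closure at high dilution.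

Step 8
Reactants: 15 11'-(triethylsilyloxy)eudesman-3'-one
Product: 16 3'-(trimethylsilyloxy)-11'-(triethylsilyloxy)eudesm-3'-ene
Conditions: Me3SiCl, NaI, Et3N, MeCN, rt → 40 °C
Reagents that add atoms: chlorotrimethylsilane, SMILES C[Si](C)(C)Cl
Why: Silyl enol ether formation with iodotrimethylsilane made in the flask and triethylamine is reversible and should give the thermodynamic tetrasubstituted C3'=C4' enol ether, helped by the allylic strain that the equatorial 4'α-methyl would suffer against the silyloxy group in the C2'=C3' isomer.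

Step 9
Reactants: 16 3'-(trimethylsilyloxy)-11'-(triethylsilyloxy)eudesm-3'-ene
Product: 18 11'-(triethylsilyloxy)eudesm-3'-en-3'-yl trifluoromethanesulfonate, via lithium enolate 17 (not isolated)
Conditions: MeLi, THF, 0 °C; then PhNTf2, −78 °C → rt
Reagents that add atoms: N-phenylbis(trifluoromethanesulfonimide), SMILES O=S(=O)(N(c1ccccc1)S(=O)(=O)C(F)(F)F)C(F)(F)F
Why: Methyllithium cleaves the O–SiMe3 bond to release the lithium enolate without regiochemical scrambling, and O-sulfonylation with the triflimide traps it as the enol triflate (regiospecific enolate trapping).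

Step 10
Reactants: 18 enol triflate
Product: 19 11'-(triethylsilyloxy)eudesm-3'-ene (α-eudesmol triethylsilyl ether)
Conditions: Pd(OAc)2 (cat.), PPh3, HCO2H, Bu3N, DMF, 60 °C
Reagents that add atoms: none
Why: Palladium-catalysed formate reduction of an enol triflate, in which oxidative addition to zerovalent palladium, formate exchange, loss of CO2 and reductive elimination replace OTf by H and leave the C3'=C4' alkene where the triflate fixed it.

Step 11
Reactants: 19 11'-(triethylsilyloxy)eudesm-3'-ene
Product: 21 11'-(triethylsilyloxy)eudesman-4'α-ol (4'β-CH3), via C4' hydroperoxide 20 (not isolated)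
Conditions: Mn(dpm)3 (cat.; dpm = 2,2,6,6-tetramethylheptane-3,5-dionate), PhSiH3, O2 (1 atm), iPrOH/CH2Cl2, 0 °C → rt; then PPh3
Reagents that add atoms: dioxygen, SMILES O=O
Why: Mukaiyama hydration, in which hydrogen-atom transfer to C3' gives the tertiary C4' radical that O2 should trap from the α (equatorial) face because the β face is shielded by the syn-axial C10' methyl, so C4' receives O α and keeps CH3 β, and PPh3 reduces the hydroperoxide to the alcohol.

Step 12
Reactants: 22 isocupressic acid
Product: 24 15-(tert-butyldimethylsilyloxy)labda-8(17),13E-dien-19-oic acid, via bis-silyl derivative 23 (not isolated)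
Conditions: tBuMe2SiCl, imidazole, DMF, rt; then K2CO3, MeOH/THF/H2O, rt
Reagents that add atoms: tert-butyldimethylsilyl chloride, SMILES CC(C)(C)[Si](C)(C)Cl
Why: Silylation of both the primary allylic alcohol and the carboxyl group followed by mild carbonate cleavage of the labile silyl ester is the standard way to a silyl ether acid, and it removes the only other nucleophile of the labdane half before the acid is activated.

Step 13
Reactants: 24 15-(tert-butyldimethylsilyloxy)labda-8(17),13E-dien-19-oic acid
Product: 25 15-(tert-butyldimethylsilyloxy)labda-8(17),13E-dien-19-oyl chloride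
Conditions: 1-chloro-N,N,2-trimethylprop-1-en-1-amine, CH2Cl2, 0 °C → rt; evaporate, use at once
Reagents that add atoms: 1-chloro-N,N,2-trimethylprop-1-en-1-amine, SMILES CC(C)=C(Cl)N(C)C
Why: An α-chloroenamine converts the carboxylic acid into the acid chloride under neutral conditions, without HCl that could shift the exocyclic alkene or cleave the allylic silyl ether.

Step 14
Reactants: 21 11'-(triethylsilyloxy)eudesman-4'α-ol; 25 acid chloride
Product: 27 11'-(triethylsilyloxy)eudesman-4'α-yl 15-(tert-butyldimethylsilyloxy)labda-8(17),13E-dien-19-oate, via potassium alkoxide 26 (not isolated)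
Conditions: 21, KH, THF, 0 °C → rt; then 25, THF, rt → 50 °C
Reagents that add atoms: none
Why: Acylation of a tertiary potassium alkoxide by an acid chloride is the established nucleophilic acyl substitution for hindered tertiary esters, the acid chloride has no α-hydrogen and so can neither enolise nor form a ketene during the long reaction time that two fully substituted neighbours demand, the silyl ethers offer the alkoxide no other electrophile, and no stereocentre is touched.

Step 15
Reactants: 27 bis-silyl ester
Product: 28 11'-hydroxyeudesman-4'α-yl 15-hydroxylabda-8(17),13E-dien-19-oate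
Conditions: Bu4NF, THF, rt → 40 °C
Reagents that add atoms: none
Why: Fluoride cleaves both the primary allylic tert-butyldimethylsilyl ether and the tertiary triethylsilyl ether, while the doubly hindered tertiary ester is inert to this reagent.

Step 16
Reactants: 28 diol ester
Product: 29 CNP0141048.1 (11'-hydroxyeudesman-4'α-yl 15-acetoxylabda-8(17),13E-dien-19-oate)
Conditions: Ac2O, pyridine, 4-(dimethylamino)pyridine (cat.), CH2Cl2, 0 °C
Reagents that add atoms: acetic anhydride, SMILES CC(=O)OC(C)=O
Why: Acetylation with acetic anhydride and pyridine is selective for the primary allylic C15 hydroxyl over the tertiary C11' hydroxyl, which does not react under these conditions.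

Compound list
1 | (S)-(+)-carvone | CC1=CC[C@@H](CC1=O)C(C)=C | starting material
2 | (1S,5S)-cis-carveol, (1S,5S)-2-methyl-5-(prop-1-en-2-yl)cyclohex-2-en-1-ol | CC1=CC[C@@H](C[C@@H]1O)C(C)=C | intermediate
3 | triethyl orthopropionate | CCC(OCC)(OCC)OCC | starting material
4 | mixed orthoester, (1S,5S)-carveyl diethyl orthopropionate | CC1=CC[C@@H](C[C@@H]1OC(CC)(OCC)OCC)C(C)=C | intermediate
5 | ketene acetal, 1-ethoxy-1-[(1S,5S)-carveyloxy]prop-1-ene | CC1=CC[C@@H](C[C@@H]1OC(OCC)=CC)C(C)=C | intermediate
6 | ethyl 2-[(1S,5R)-2-methyl-5-(prop-1-en-2-yl)cyclohex-2-en-1-yl]propanoate, both C4' epimers | CCOC(=O)C(C)[C@@H]1C[C@H](C(C)=C)CC=C1C | intermediate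
7 | alkylmercury acetate, ethyl 2-[(1S,5R)-5-[1-(acetoxymercurio)-2-hydroxypropan-2-yl]-2-methylcyclohex-2-en-1-yl]propanoate | CCOC(=O)C(C)[C@@H]1C[C@H](C(C)(O)C[Hg]OC(C)=O)CC=C1C | intermediate
8 | ethyl 2-[(1S,5R)-5-(2-hydroxypropan-2-yl)-2-methylcyclohex-2-en-1-yl]propanoate | CCOC(=O)C(C)[C@@H]1C[C@H](C(C)(C)O)CC=C1C | intermediate
9 | ethyl 2-[(1S,5R)-2-methyl-5-[2-(triethylsilyloxy)propan-2-yl]cyclohex-2-en-1-yl]propanoate | CCOC(=O)C(C)[C@@H]1C[C@H](C(C)(C)O[Si](CC)(CC)CC)CC=C1C | intermediate
10 | N-methoxy-N-methyl-2-[(1S,5R)-2-methyl-5-[2-(triethylsilyloxy)propan-2-yl]cyclohex-2-en-1-yl]propanamide | CON(C)C(=O)C(C)[C@@H]1C[C@H](C(C)(C)O[Si](CC)(CC)CC)CC=C1C | intermediate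
11 | vinylmagnesium bromide | C=C[Mg]Br | starting material
12 | magnesium chelate (bromomagnesium alkoxide of the vinyl adduct of 10) | C=CC(O[Mg]Br)(N(C)OC)C(C)[C@@H]1C[C@H](C(C)(C)O[Si](CC)(CC)CC)CC=C1C | intermediate
13 | 4-[(1S,5R)-2-methyl-5-[2-(triethylsilyloxy)propan-2-yl]cyclohex-2-en-1-yl]pent-1-en-3-one, both C4' epimers (key-step precursor) | C=CC(=O)C(C)[C@@H]1C[C@H](C(C)(C)O[Si](CC)(CC)CC)CC=C1C | intermediate
14 | 11'-(triethylsilyloxy)eudesman-3'-one, trans-fused, C4' epimer mixture | CC1C(=O)CC[C@]2(C)CC[C@@H](C(C)(C)O[Si](CC)(CC)CC)C[C@H]21 | intermediate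
15 | 11'-(triethylsilyloxy)eudesman-3'-one, trans-fused, 4'α-CH3, 5'α-H, 7'β side chain, 10'β-CH3 (key-step product) | C[C@@H]1C(=O)CC[C@]2(C)CC[C@@H](C(C)(C)O[Si](CC)(CC)CC)C[C@H]21 | intermediate
16 | 3'-(trimethylsilyloxy)-11'-(triethylsilyloxy)eudesm-3'-ene | CC1=C(O[Si](C)(C)C)CC[C@]2(C)CC[C@@H](C(C)(C)O[Si](CC)(CC)CC)C[C@H]21 | intermediate
17 | lithium 11'-(triethylsilyloxy)eudesm-3'-en-3'-olate | CC1=C(O[Li])CC[C@]2(C)CC[C@@H](C(C)(C)O[Si](CC)(CC)CC)C[C@H]21 | intermediate
18 | 11'-(triethylsilyloxy)eudesm-3'-en-3'-yl trifluoromethanesulfonate | CC1=C(OS(=O)(=O)C(F)(F)F)CC[C@]2(C)CC[C@@H](C(C)(C)O[Si](CC)(CC)CC)C[C@H]21 | intermediate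
19 | 11'-(triethylsilyloxy)eudesm-3'-ene (α-eudesmol triethylsilyl ether) | CC1=CCC[C@]2(C)CC[C@@H](C(C)(C)O[Si](CC)(CC)CC)C[C@H]21 | intermediate
20 | 4'α-hydroperoxy-11'-(triethylsilyloxy)eudesmane (4'β-CH3) | C[C@@]1(OO)CCC[C@]2(C)CC[C@@H](C(C)(C)O[Si](CC)(CC)CC)C[C@H]21 | intermediate
21 | 11'-(triethylsilyloxy)eudesman-4'α-ol (4'β-CH3) | C[C@@]1(O)CCC[C@]2(C)CC[C@@H](C(C)(C)O[Si](CC)(CC)CC)C[C@H]21 | intermediate
22 | isocupressic acid, 15-hydroxylabda-8(17),13E-dien-19-oic acid | C=C1CC[C@@H]2[C@](C)(CCC[C@]2(C)C(=O)O)[C@H]1CC/C(C)=C/CO | starting material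
23 | tert-butyldimethylsilyl 15-(tert-butyldimethylsilyloxy)labda-8(17),13E-dien-19-oate | C=C1CC[C@@H]2[C@](C)(CCC[C@]2(C)C(=O)O[Si](C)(C)C(C)(C)C)[C@H]1CC/C(C)=C/CO[Si](C)(C)C(C)(C)C | intermediate
24 | 15-(tert-butyldimethylsilyloxy)labda-8(17),13E-dien-19-oic acid | C=C1CC[C@@H]2[C@](C)(CCC[C@]2(C)C(=O)O)[C@H]1CC/C(C)=C/CO[Si](C)(C)C(C)(C)C | intermediate
25 | 15-(tert-butyldimethylsilyloxy)labda-8(17),13E-dien-19-oyl chloride | C=C1CC[C@@H]2[C@](C)(CCC[C@]2(C)C(Cl)=O)[C@H]1CC/C(C)=C/CO[Si](C)(C)C(C)(C)C | intermediate
26 | potassium 11'-(triethylsilyloxy)eudesman-4'α-olate | C[C@@]1([O-])CCC[C@]2(C)CC[C@@H](C(C)(C)O[Si](CC)(CC)CC)C[C@H]21.[K+] | intermediate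
27 | 11'-(triethylsilyloxy)eudesman-4'α-yl 15-(tert-butyldimethylsilyloxy)labda-8(17),13E-dien-19-oate | C=C1CC[C@@H]2[C@](C)(CCC[C@]2(C)C(=O)O[C@]2(C)CCC[C@]3(C)CC[C@@H](C(C)(C)O[Si](CC)(CC)CC)C[C@H]32)[C@H]1CC/C(C)=C/CO[Si](C)(C)C(C)(C)C | intermediate
28 | 11'-hydroxyeudesman-4'α-yl 15-hydroxylabda-8(17),13E-dien-19-oate | C=C1CC[C@@H]2[C@](C)(CCC[C@]2(C)C(=O)O[C@]2(C)CCC[C@]3(C)CC[C@@H](C(C)(C)O)C[C@H]32)[C@H]1CC/C(C)=C/CO | intermediate
29 | CNP0141048.1, 11'-hydroxyeudesman-4'α-yl 15-acetoxylabda-8(17),13E-dien-19-oate | C=C1CC[C@@H]2[C@](C)(CCC[C@]2(C)C(=O)O[C@]2(C)CCC[C@]3(C)CC[C@@H](C(C)(C)O)C[C@H]32)[C@H]1CC/C(C)=C/COC(C)=O | target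

Total step count: 16. Longest linear sequence: 14 steps (steps 1–11 and 14–16 from (S)-carvone); steps 12 and 13 are the two-step labdane branch that joins at step 14.

Steps most likely to fail

Step 7. The C1'–C10' bond may form on the wrong face of the C10' radical (cis-fused decalin), or the radical may be reduced or add to a second molecule before ring A closes. The fallback builds the quaternary carbon by an intermolecular radical conjugate addition, where steric approach rather than a tether decides the face, and closes ring A afterwards by a polar condensation. It sets out from ester 9. Coupling of 9 with methyl acrylate under Fe(acac)3/PhSiH3 in EtOH/ethylene glycol should give the diester F1, the acrylate entering C10' anti to the branched C5' chain. KOtBu in THF should then close ring A by Dieckmann condensation to the β-keto ester F2; either condensation mode leads to the same ring-A ketone once the extra ester carbon is lost, and the enolisable isomer F2 is the one that accumulates. LiCl in wet DMSO at 150 °C removes the methoxycarbonyl group to give 14, and K2CO3 in MeOH returns to the route at ketone 15.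

Step 14. Acyl transfer may be too slow, because the alkoxide carbon C4' and the acyl carbon C19 each sit next to fully substituted carbons, so the alkoxide is recovered or the acid chloride is consumed by adventitious water. The fallback reverses the polarity: the eudesmane becomes the electrophile and the carboxylate the nucleophile, whose oxygen is remote from the quaternary C4 of the labdane. It sets out from alcohol 21. Cl3CCN with catalytic KH in Et2O should give the tertiary trichloroacetimidate F3. Warming F3 with acid 24 in cyclohexane/CH2Cl2 should give ester 27 by protonation and ion-pair collapse, the carboxylate attacking C4' from the α face away from the syn-axial C10' methyl. Alkene 19 formed by elimination can be recycled through step 11. The fallback returns to the route at 27.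

Step 8. Enolisation may run towards C2' instead of C4', since a trans ring fusion favours a C2'=C3' double bond, which would give the wrong enol ether and later the wrong alkene. The fallback avoids enolate regiochemistry and replaces steps 8–10. It sets out from ketone 15. NaBH4 in MeOH should give the equatorial 3'β-alcohol F4 by axial hydride delivery. Methyl N-(triethylammoniosulfonyl)carbamate in toluene at 80 °C converts F4 into the sulfamate ester F5, whose syn elimination (Burgess dehydration) should take the cis tertiary hydrogen at C4' and return to the route at alkene 19. Any C2'=C3' alkene is inert to the hydration of step 11 and is separated there from alcohol 21.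

Further compounds
F1 | step 7 | ethyl 2-[2-(3-methoxy-3-oxopropyl)-2-methyl-5-[2-(triethylsilyloxy)propan-2-yl]cyclohexyl]propanoate (C10' quaternary with β-CH3 and α-CH2CH2CO2Me; C5' chain and C7' group cis) | CCOC(=O)C(C)[C@@H]1C[C@H](C(C)(C)O[Si](CC)(CC)CC)CC[C@@]1(C)CCC(=O)OC
F2 | step 7 | methyl 3'-oxo-11'-(triethylsilyloxy)eudesmane-2'-carboxylate (trans-fused, C2' and C4' epimers) | COC(=O)C1C[C@]2(C)CC[C@@H](C(C)(C)O[Si](CC)(CC)CC)C[C@H]2C(C)C1=O
F3 | step 14 | 11'-(triethylsilyloxy)eudesman-4'α-yl 2,2,2-trichloroacetimidate | C[C@@]1(OC(=N)C(Cl)(Cl)Cl)CCC[C@]2(C)CC[C@@H](C(C)(C)O[Si](CC)(CC)CC)C[C@H]21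
F4 | step 8 | 11'-(triethylsilyloxy)eudesman-3'β-ol (4'α-CH3) | C[C@@H]1[C@@H](O)CC[C@]2(C)CC[C@@H](C(C)(C)O[Si](CC)(CC)CC)C[C@H]21
F5 | step 8 | triethylammonium salt of the 3'β-O-[N-(methoxycarbonyl)sulfamate] of F4 | C[C@@H]1[C@@H](OS(=O)(=O)[N-]C(=O)OC)CC[C@]2(C)CC[C@@H](C(C)(C)O[Si](CC)(CC)CC)C[C@H]21.CC[NH+](CC)CC
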